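**Retrosynthetic overview**
- Didemnimide D ⇐ oxidative double decarboxylation of 3-(6-bromoindol-3-yl)-4-(1-methylimidazol-5-yl)pyrrole-2,5-dicarboxylic acid, so the maleimide is the pyrrole ring itself, re-oxidised.
- That pyrrole (as its diethyl ester) ⇐ one-pot Cβ–Cβ bond formation and C–N condensation between a 6-bromoindol-3-ylpyruvate (tryptophan-type α-keto acid unit) and a 2-azido-3-(1-methylimidazol-5-yl)acrylate (histidine-type α-imino acid unit, two electrons oxidised at Cβ).
- Indolylpyruvate ⇐ 6-bromoindole + ethyl bromopyruvate oxime (nitrosoalkene alkylation), then deoximation; azidoacrylate ⇐ 1-methylimidazole-5-carbaldehyde + ethyl azidoacetate.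
- Ring order: indole and imidazole are bought; the pyrrole is the only ring built (step 4) and is converted, not rebuilt, into the maleimide (step 5).

Assumptions: the target has no stereocentre or stereogenic double bond, so there is no enantiomer to select; the presumed biogenesis is taken, by analogy with the chromopyrrolic acid pathway to indolylmaleimides, as Cβ–Cβ union of a tryptophan-derived and a histidine-derived α-keto/α-imino acid, N-closure to a pyrrole-2,5-dicarboxylic acid and oxidative double decarboxylation; ethyl bromopyruvate oxime and ethyl azidoacetate are taken as catalogue reagents.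

**Step 1**
Reactants: 1 6-bromo-1H-indole; 2 ethyl (Z)-3-bromo-2-(hydroxyimino)propanoate
Product: 4 ethyl (E)-3-(6-bromo-1H-indol-3-yl)-2-(hydroxyimino)propanoate, via nitrosoacrylate 3 (not isolated)
Conditions: 1 (2 equiv, excess recovered), Na2CO3 (5 equiv), CH2Cl2, rt, 16 h
Reagents that add atoms: none
Why: Base-induced 1,4-elimination of HBr from 2 gives the transient nitrosoalkene 3, which the indole captures at C3 (Gilchrist nitrosoalkene alkylation of indoles) to give the oxime of the tryptophan-type α-keto ester; no stereocentre is formed and the oxime geometry is irrelevant because it is destroyed in step 2.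

**Step 2**
Reactants: 4 ethyl (E)-3-(6-bromo-1H-indol-3-yl)-2-(hydroxyimino)propanoate
Product: 6 ethyl 3-(6-bromo-1H-indol-3-yl)-2-oxopropanoate, via NH-imine 5 (not isolated)
Conditions: TiCl3 (aq. HCl solution, 2.2 equiv), THF/H2O, 0 °C to rt, 1 h
Reagents that add atoms: water, O
Why: Trivalent titanium cleaves the N–O bond (TiCl3 reductive deoximation) and the NH-imine/enamine 5 is hydrolysed in the acidic aqueous medium to the α-keto ester, which resists further reduction because it sits largely as its conjugated enol; no stereocentre is formed.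

**Step 3**
Reactants: 7 1-methyl-1H-imidazole-5-carbaldehyde; 8 ethyl azidoacetate
Product: 9 ethyl (Z)-2-azido-3-(1-methyl-1H-imidazol-5-yl)prop-2-enoate
Conditions: 8 (4 equiv), NaOEt (4 equiv), EtOH, −15 to 0 °C, 4 h; aq. NH4Cl quench
Reagents that add atoms: none
Why: Knittel (Knoevenagel-type) condensation of the non-enolisable aldehyde with the azidoacetate anion followed by E1cB loss of hydroxide gives the thermodynamically preferred Z-azidoacrylate (imidazolyl trans to the ester), an electrophilic equivalent of the histidine-type α-imino acid oxidised by two electrons at Cβ; no stereocentre is formed.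

**Step 4**
Reactants: 6 ethyl 3-(6-bromo-1H-indol-3-yl)-2-oxopropanoate; 9 ethyl (Z)-2-azido-3-(1-methyl-1H-imidazol-5-yl)prop-2-enoate
Product: 11 diethyl 3-(6-bromo-1H-indol-3-yl)-4-(1-methyl-1H-imidazol-5-yl)-1H-pyrrole-2,5-dicarboxylate, via imino keto diester 10 (not isolated)
Conditions: 6 (1.2 equiv), Cu(NTf2)2 (20 mol %), H2O (2 equiv), MeCN, 40 °C, dark, 12 h
Reagents that add atoms: none
Why: Proposed new method: the divalent-copper enolate of arylpyruvate 6 adds 1,4 to azidoacrylate 9 at the imidazolyl-bearing carbon (the Cβ–Cβ bond of the biogenesis), the α-azido ester enolate expels N2 to give NH-imine 10, whose nitrogen condenses with the adjacent ketone, and the resulting 3H-pyrrole tautomerises to the aromatic 1H-pyrrole; the azide serves as the internal two-electron oxidant, the temperature is kept below the onset of azirine formation (which would give the regioisomeric pyrrole), and the closest known reaction type is the copper-catalysed 1,4-addition/denitrogenative condensation of 1,3-dicarbonyl compounds with 2-azidoacrylates to NH-pyrroles, here extended to an α-keto ester pronucleophile; the two transient stereocentres of 10 are erased on aromatisation.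

**Step 5**
Reactants: 11 diethyl 3-(6-bromo-1H-indol-3-yl)-4-(1-methyl-1H-imidazol-5-yl)-1H-pyrrole-2,5-dicarboxylate
Product: 14 Didemnimide D, via pyrrole diacid 12 (not isolated), via lactam acid 13 (not isolated)
Conditions: KOH (6 equiv), EtOH/H2O, 75 °C; AcOH to pH 7–8; then pyridine, 30% H2O2 (1.5 equiv), O2 (1 atm), 60 °C, dark
Reagents that add atoms: hydrogen peroxide, OO; dioxygen, O=O
Why: Proposed new method: after routine saponification, H2O2 hydroxylates the pyrrole ipso to one carboxylate with loss of CO2 to give lactam acid 13 (the known H2O2/pyridine conversion of pyrrole-α-carboxylic acids into 3-pyrrolin-2-ones), whose electron-rich 2-hydroxypyrrole tautomer is autoxidised by O2 at the carboxyl-bearing C5 to an α-hydroperoxy acid that fragments with loss of CO2 and hydroxide to the second imide carbonyl (closest known types: oxidative decarboxylation of α-hydroperoxy acids and oxygen-dependent decarboxylative oxidation of pyrrole-2-carboxylic acids); the conditions are non-acidic, metal-free and dark to spare the 3-substituted indole and the imidazole and to avoid photocyclisation of the product, and no stereocentre is present in 14.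

**Compound list**
1 | 6-bromo-1H-indole | Brc1ccc2cc[nH]c2c1 | starting material
2 | ethyl (Z)-3-bromo-2-(hydroxyimino)propanoate (ethyl bromopyruvate oxime) | CCOC(=O)/C(CBr)=N/O | starting material
3 | ethyl 2-nitrosoprop-2-enoate (nitrosoacrylate) | C=C(N=O)C(=O)OCC | intermediate (not isolated)
4 | ethyl (E)-3-(6-bromo-1H-indol-3-yl)-2-(hydroxyimino)propanoate | CCOC(=O)/C(Cc1c[nH]c2cc(Br)ccc12)=N/O | intermediate
5 | ethyl 3-(6-bromo-1H-indol-3-yl)-2-iminopropanoate (NH-imine) | CCOC(=O)C(=N)Cc1c[nH]c2cc(Br)ccc12 | intermediate (not isolated)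
6 | ethyl 3-(6-bromo-1H-indol-3-yl)-2-oxopropanoate (drawn as keto form; largely enol) | CCOC(=O)C(=O)Cc1c[nH]c2cc(Br)ccc12 | intermediate
7 | 1-methyl-1H-imidazole-5-carbaldehyde | Cn1cncc1C=O | starting material
8 | ethyl azidoacetate | CCOC(=O)CN=[N+]=[N-] | starting material
9 | ethyl (Z)-2-azido-3-(1-methyl-1H-imidazol-5-yl)prop-2-enoate | CCOC(=O)/C(N=[N+]=[N-])=C/c1cncn1C | intermediate
10 | diethyl 3-(6-bromo-1H-indol-3-yl)-5-imino-4-(1-methyl-1H-imidazol-5-yl)-2-oxohexanedioate (imino keto diester; transient mixture of racemic diastereomers) | CCOC(=O)C(=O)C(c1c[nH]c2cc(Br)ccc12)C(c1cncn1C)C(=N)C(=O)OCC | intermediate (not isolated)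
11 | diethyl 3-(6-bromo-1H-indol-3-yl)-4-(1-methyl-1H-imidazol-5-yl)-1H-pyrrole-2,5-dicarboxylate | CCOC(=O)c1[nH]c(C(=O)OCC)c(-c2cncn2C)c1-c1c[nH]c2cc(Br)ccc12 | intermediate
12 | 3-(6-bromo-1H-indol-3-yl)-4-(1-methyl-1H-imidazol-5-yl)-1H-pyrrole-2,5-dicarboxylic acid (pyrrole diacid; first formed as its dipotassium salt) | OC(=O)c1[nH]c(C(=O)O)c(-c2cncn2C)c1-c1c[nH]c2cc(Br)ccc12 | intermediate (not isolated)
13 | 3-(6-bromo-1H-indol-3-yl)-4-(1-methyl-1H-imidazol-5-yl)-5-oxo-2,5-dihydro-1H-pyrrole-2-carboxylic acid (lactam acid; racemic, one of two regioisomers shown, both converge on 14) | OC(=O)C1NC(=O)C(c2cncn2C)=C1c1c[nH]c2cc(Br)ccc12 | intermediate (not isolated)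
14 | Didemnimide D, 3-(6-bromo-1H-indol-3-yl)-4-(1-methyl-1H-imidazol-5-yl)-1H-pyrrole-2,5-dione (achiral) | Cn1cncc1C1=C(c2c[nH]c3cc(Br)ccc23)C(=O)NC1=O | target

**Step count and risk**
Total steps: 5. Longest linear sequence: 4 steps (1 → 4 → 6 → 11 → 14); the imidazole arm (7 + 8 → 9) is one step and joins at step 4.

The three steps most likely to fail:

Step 4 (the copper enolate may be sequestered by the imidazole, or the electron-rich azidoacrylate may be too poor an acceptor). The fallback sets out from 9 and 6 and returns at 11. Azidoacrylate 9 is converted by Staudinger reduction (PPh3, THF/H2O) and mild aqueous HCl hydrolysis of the resulting enamine into ethyl 3-(1-methyl-1H-imidazol-5-yl)-2-oxopropanoate F1. The lithium enolates of 6 and F1 (LiN(SiMe3)2, THF, −78 °C) are then joined by oxidative enolate heterocoupling with I2 to give the 1,4-diketone diethyl 3-(6-bromo-1H-indol-3-yl)-4-(1-methyl-1H-imidazol-5-yl)-2,5-dioxohexanedioate F2. The coupling is statistical; the two homodimers carry zero and two basic imidazoles and are removed by acid–base partition. Paal–Knorr condensation of F2 with NH4OAc in AcOH at 60 °C gives 11.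

Step 5 (the indole or imidazole may be oxidised competitively, or the sequence may stall after the first decarboxylation). The fallback sets out from 11 and returns at 14. Ester 11 is saponified and diacid 12 is isolated. Dye-sensitised photooxygenation (methylene blue, O2, 660 nm LED, aq. NaHCO3/MeOH, 0 °C; red light that neither substrate nor product absorbs) adds singlet oxygen across the pyrrole, and decarboxylative endoperoxide fragmentation gives 3-(6-bromo-1H-indol-3-yl)-2-hydroxy-4-(1-methyl-1H-imidazol-5-yl)-5-oxo-2,5-dihydro-1H-pyrrole-2-carboxylic acid F3 (with its regioisomer, which converges). Pb(OAc)4 (1.05 equiv, AcOH/CH2Cl2, 0 °C, dark) then effects glycol-type oxidative decarboxylation of this α-hydroxy acid to 14.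

Step 2 (incomplete deoximation, or pinacol-type over-reduction of the activated keto ester by TiCl3). The fallback sets out from 1 and returns at 6, bypassing 4. Sc(OTf)3-catalysed Friedel–Crafts opening of ethyl oxirane-2-carboxylate at its CH2 terminus by indole 1 (CH2Cl2, rt) gives racemic ethyl 3-(6-bromo-1H-indol-3-yl)-2-hydroxypropanoate F4. Dess–Martin periodinane (NaHCO3, CH2Cl2, 0 °C) oxidises F4 to 6.

**Further compounds**
F1 | step 4 | ethyl 3-(1-methyl-1H-imidazol-5-yl)-2-oxopropanoate | CCOC(=O)C(=O)Cc1cncn1C
F2 | step 4 | diethyl 3-(6-bromo-1H-indol-3-yl)-4-(1-methyl-1H-imidazol-5-yl)-2,5-dioxohexanedioate (mixture of racemic diastereomers) | CCOC(=O)C(=O)C(c1c[nH]c2cc(Br)ccc12)C(c1cncn1C)C(=O)C(=O)OCC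
F3 | step 5 | 3-(6-bromo-1H-indol-3-yl)-2-hydroxy-4-(1-methyl-1H-imidazol-5-yl)-5-oxo-2,5-dihydro-1H-pyrrole-2-carboxylic acid (racemic) | OC(=O)C1(O)NC(=O)C(c2cncn2C)=C1c1c[nH]c2cc(Br)ccc12
F4 | step 2 | ethyl 3-(6-bromo-1H-indol-3-yl)-2-hydroxypropanoate (racemic) | CCOC(=O)C(O)Cc1c[nH]c2cc(Br)ccc12
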